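**Plan**

- Retrosynthesis: the two acetals are removed first. Ring C is then opened at O1–C2 with removal of the C3 hydroxyl (back to a 2'-hydroxychalcone). The chalcone is cut at Cα=Cβ into 4-methoxybenzaldehyde and an acetophenone. Ring A is cut at C6–C7 and C4a–C8a, and the bond between the quaternary carbon and its vinyl group is cut last.
- Enabling feature (flavone numbering: O1, C2, C3, C4 in ring C; C4a, C5, C6, C7, C8, C8a in ring A; ring B at C2): the three ring-A oxygens sit on alternate carbons. The two on C7 and C8a flank the alkylated C8 and mark those carbons as former acyl carbons. The C7–C8–C8a triad therefore maps onto a 2-substituted malonyl unit, and C6, C5, C4a with the acetyl carbons (C4, C3) map onto acetylacetone.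
- Forward order: the side chain is fixed on a malonate by conjugate addition, ring A is built around it (step 5), an aldol condensation brings in ring B, and an oxidative cyclisation through the C8a oxygen closes ring C.
- Stereochemistry: the target has no stereocentre. The E chalcone double bond (thermodynamic) and a transient trans-dihydroflavonol are the only stereo elements on the way, and both vanish when ring C becomes aromatic.

Key step: step 5

Remark: the (3Z) geometry written for the silyl enol ethers is the expected one; it is lost in step 5 and has no bearing on the product.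

**Route**

Step 1
Reactants: 1 diethyl isopropylidenemalonate; 2 vinylmagnesium bromide
Product: 3 diethyl 2-(2-methylbut-3-en-2-yl)propanedioate
Conditions: CuI (10 mol %), THF, −20 °C to 0 °C; then 1 M aq. HCl
Reagents that add atoms: none
Why: CuI-catalysed conjugate addition of the vinyl Grignard reagent (through a vinylcuprate of monovalent copper) to the doubly activated alkylidene malonate should place the vinyl group on the β-carbon and create the quaternary carbon before any arene exists, 1,2-addition to the esters being slower than the cuprate pathway.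

Step 2
Reactants: 3 diethyl 2-(2-methylbut-3-en-2-yl)propanedioate
Product: 4 2-(2-methylbut-3-en-2-yl)propanedioic acid
Conditions: KOH (6 equiv), EtOH/H2O, reflux; then aq. HCl, 0 °C, pH 1
Reagents that add atoms: potassium hydroxide, [K+].[OH-]
Why: Saponification of both ethyl esters with excess hydroxide is a standard ester hydrolysis that the quaternary neighbour slows but cannot divert (no β-hydrogen, no leaving group), and cold acidification should give the diacid without decarboxylation.

Step 3
Reactants: 4 2-(2-methylbut-3-en-2-yl)propanedioic acid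
Product: 5 2-(2-methylbut-3-en-2-yl)propanedioyl dichloride
Conditions: (COCl)2 (3 equiv), DMF (cat.), CH2Cl2, 0 °C to rt; evaporate, use crude
Reagents that add atoms: oxalyl chloride, O=C(Cl)C(Cl)=O
Why: Acyl chloride formation through the Vilsmeier-type chloroiminium salt from DMF and oxalyl chloride runs at or below room temperature, which should avoid loss of HCl to a chlorocarbonyl ketene and addition of HCl to the monosubstituted alkene.

Step 4
Reactants: 6 acetylacetone
Product: 8 (3Z)-2,4-bis(trimethylsilyloxy)penta-1,3-diene, via mono-silyl enol ether 7 (not isolated)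
Conditions: Me3SiOTf (2.2 equiv), Et3N (2.5 equiv), Et2O, 0 °C to rt; distil under reduced pressure
Reagents that add atoms: trimethylsilyl trifluoromethanesulfonate, C[Si](C)(C)OS(=O)(=O)C(F)(F)F
Why: Two successive soft enolisations with Me3SiOTf and Et3N (silyl enol ether formation) should first give the conjugated mono-ether 7 and then silylate its remaining methyl ketone at the terminal position, the standard one-flask entry to 1,3-bis(silyloxy)-1,3-dienes of 1,3-diketones.

Step 5
Reactants: 5 2-(2-methylbut-3-en-2-yl)propanedioyl dichloride; 8 (3Z)-2,4-bis(trimethylsilyloxy)penta-1,3-diene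
Product: 11 1-[2,4,6-trihydroxy-3-(2-methylbut-3-en-2-yl)phenyl]ethan-1-one, via acyclic keto acid chloride 9 (not isolated), via cyclohexanetrione 10 (not isolated)
Conditions: TiCl4 (2 equiv), CH2Cl2 (0.02 M), 8 added last, −78 °C to 20 °C; then 1 M aq. HCl
Reagents that add atoms: none
Why: Proposed new method: TiCl4 activates one acyl chloride of 5, the terminal CH2 of 8 (its most nucleophilic carbon) adds in a Mukaiyama-type C-acylation with loss of chloride and Me3SiCl to form C6–C7 and give 9, whose remaining silyloxy enone becomes a titanium 1,3-diketonate; the central carbon of that chelate (C4a) then acylates the second acyl chloride (C8a) to give trione 10, which enolises irreversibly to the phloroglucinol 11. The closest known reaction type is the TiCl4-mediated formal [3+3] cyclocondensation of 1,3-bis(silyloxy)-1,3-dienes with 1,3-dielectrophiles such as 3-silyloxy enones and 3-silyloxyalk-2-enoyl chlorides, which gives salicylates and resorcinols, together with the C-acylation of silyl enol ethers by acid chlorides; new here is a malonyl dichloride as double acyl donor, which raises the product to the phloroglucinol oxidation level. Ring A closes in a 6-(enolexo)-exo-trig mode, the carbonyl of the acyl chloride lying outside the forming ring and chloride leaving after the addition. No stereocentre survives, since the CH centres of 9 and 10 are erased by enolisation. The step needs C- and not O-acylation at the ring closure (attack by the C5 oxygen would give a 4-hydroxy-2-pyranone), and this should be secured by titanium holding the C5 and acetyl oxygens in the chelate so that only carbon is free, by the low temperature and by the aromatisation that pulls the carbon pathway forward. Because 5 is symmetric the order of the two C–C bond formations does not change the constitution, high dilution should hold back oligomers, and the silyl dienol ether far outpaces the isolated vinyl group as a nucleophile.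

Step 6
Reactants: 11 1-[2,4,6-trihydroxy-3-(2-methylbut-3-en-2-yl)phenyl]ethan-1-one
Product: 12 1-[2-hydroxy-4,6-bis(methoxymethoxy)-3-(2-methylbut-3-en-2-yl)phenyl]ethan-1-one
Conditions: MOMCl (2.3 equiv), iPr2NEt (3 equiv), CH2Cl2, 0 °C to rt
Reagents that add atoms: chloromethyl methyl ether, COCCl
Why: O-Alkylation of phenols with MOMCl and a hindered amine base (Williamson-type acetal formation) should take the C7 and C5 hydroxyls (C4 and C6 of the acetophenone), while the C8a hydroxyl, wedged between the quaternary carbon and the acetyl group and hydrogen-bonded to the carbonyl, should stay free.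

Step 7
Reactants: 12 1-[2-hydroxy-4,6-bis(methoxymethoxy)-3-(2-methylbut-3-en-2-yl)phenyl]ethan-1-one; 13 4-methoxybenzaldehyde
Product: 14 (2E)-1-[2-hydroxy-4,6-bis(methoxymethoxy)-3-(2-methylbut-3-en-2-yl)phenyl]-3-(4-methoxyphenyl)prop-2-en-1-one
Conditions: KOH (50 % aq.), EtOH, rt; then aq. HCl to pH 6
Reagents that add atoms: none
Why: Claisen–Schmidt condensation of the methyl ketone enolate with the non-enolisable aldehyde followed by E1cB dehydration should give the E enone under thermodynamic control, and the acetals and the isolated alkene are inert to aqueous alcoholic KOH.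

Step 8
Reactants: 14 (2E)-1-[2-hydroxy-4,6-bis(methoxymethoxy)-3-(2-methylbut-3-en-2-yl)phenyl]-3-(4-methoxyphenyl)prop-2-en-1-one
Product: 16 3-hydroxy-5,7-bis(methoxymethoxy)-2-(4-methoxyphenyl)-8-(2-methylbut-3-en-2-yl)-4H-chromen-4-one, via trans-dihydroflavonol 15 (not isolated)
Conditions: 30 % aq. H2O2, 2 M aq. NaOH, MeOH, 0 °C to rt; then aq. HCl to pH 6
Reagents that add atoms: hydrogen peroxide, OO
Why: In the Algar–Flynn–Oyamada reaction the only free phenoxide (the C8a oxygen) adds to the β-carbon in a 6-endo-trig oxa-Michael closure while the enolate is hydroxylated by H2O2 to give racemic trans-dihydroflavonol 15 (trans by the diequatorial preference), which alkaline peroxide dehydrogenates to the flavonol, and the unactivated vinyl group does not react with nucleophilic peroxide.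

Step 9
Reactants: 16 3-hydroxy-5,7-bis(methoxymethoxy)-2-(4-methoxyphenyl)-8-(2-methylbut-3-en-2-yl)-4H-chromen-4-one
Product: 17 3,5,7-trihydroxy-2-(4-methoxyphenyl)-8-(2-methylbut-3-en-2-yl)-4H-chromen-4-one
Conditions: 3 M aq. HCl, MeOH, 50 °C
Reagents that add atoms: none
Why: Acid-catalysed acetal exchange with methanol removes both methoxymethyl groups as dimethoxymethane (MOM cleavage), and at this acidity and temperature the monosubstituted alkene should not be protonated.

**Compound list**

1 | diethyl 2-(propan-2-ylidene)propanedioate (diethyl isopropylidenemalonate) | CCOC(=O)C(=C(C)C)C(=O)OCC | starting material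
2 | vinylmagnesium bromide | C=C[Mg]Br | starting material
3 | diethyl 2-(2-methylbut-3-en-2-yl)propanedioate | CCOC(=O)C(C(C)(C)C=C)C(=O)OCC | intermediate
4 | 2-(2-methylbut-3-en-2-yl)propanedioic acid | OC(=O)C(C(C)(C)C=C)C(=O)O | intermediate
5 | 2-(2-methylbut-3-en-2-yl)propanedioyl dichloride | C=CC(C)(C)C(C(Cl)=O)C(Cl)=O | intermediate
6 | pentane-2,4-dione (acetylacetone) | CC(=O)CC(C)=O | starting material
7 | (3Z)-4-(trimethylsilyloxy)pent-3-en-2-one | CC(=O)/C=C(/C)O[Si](C)(C)C | intermediate (not isolated)
8 | (3Z)-2,4-bis(trimethylsilyloxy)penta-1,3-diene | C=C(O[Si](C)(C)C)/C=C(/C)O[Si](C)(C)C | intermediate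
9 | (6Z)-2-(2-methylbut-3-en-2-yl)-3,5-dioxo-7-(trimethylsilyloxy)oct-6-enoyl chloride (racemic; titanium-bound in the flask) | C=CC(C)(C)C(C(Cl)=O)C(=O)CC(=O)/C=C(/C)O[Si](C)(C)C | intermediate (not isolated)
10 | 2-acetyl-4-(2-methylbut-3-en-2-yl)cyclohexane-1,3,5-trione (keto tautomer of 11; CH centres undefined) | CC(=O)C1C(=O)CC(=O)C(C(C)(C)C=C)C1=O | intermediate (not isolated)
11 | 1-[2,4,6-trihydroxy-3-(2-methylbut-3-en-2-yl)phenyl]ethan-1-one | CC(=O)c1c(O)cc(O)c(C(C)(C)C=C)c1O | intermediate
12 | 1-[2-hydroxy-4,6-bis(methoxymethoxy)-3-(2-methylbut-3-en-2-yl)phenyl]ethan-1-one | CC(=O)c1c(OCOC)cc(OCOC)c(C(C)(C)C=C)c1O | intermediate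
13 | 4-methoxybenzaldehyde | COc1ccc(C=O)cc1 | starting material
14 | (2E)-1-[2-hydroxy-4,6-bis(methoxymethoxy)-3-(2-methylbut-3-en-2-yl)phenyl]-3-(4-methoxyphenyl)prop-2-en-1-one | COc1ccc(/C=C/C(=O)c2c(OCOC)cc(OCOC)c(C(C)(C)C=C)c2O)cc1 | intermediate
15 | (2R*,3R*)-3-hydroxy-5,7-bis(methoxymethoxy)-2-(4-methoxyphenyl)-8-(2-methylbut-3-en-2-yl)-2,3-dihydro-4H-chromen-4-one (racemic trans; one enantiomer drawn) | COCOc1cc(OCOC)c(C(C)(C)C=C)c2O[C@H](c3ccc(OC)cc3)[C@@H](O)C(=O)c12 | intermediate (not isolated)
16 | 3-hydroxy-5,7-bis(methoxymethoxy)-2-(4-methoxyphenyl)-8-(2-methylbut-3-en-2-yl)-4H-chromen-4-one | COCOc1cc(OCOC)c(C(C)(C)C=C)c2oc(-c3ccc(OC)cc3)c(O)c(=O)c12 | intermediate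
17 | 3,5,7-trihydroxy-2-(4-methoxyphenyl)-8-(2-methylbut-3-en-2-yl)-4H-chromen-4-one | C=CC(C)(C)c1c(O)cc(O)c2c(=O)c(O)c(-c3ccc(OC)cc3)oc12 | target

**Count and risks**

Total step count: 9. Longest linear sequence: 8 steps (steps 1, 2, 3, 5, 6, 7, 8, 9, from compound 1); the diene branch (step 4) joins at step 5.

The three steps most likely to fail:

First, step 5. The ring closure may run through the C5 oxygen (lactonisation to a pyranone) or between molecules instead of through carbon, because an acyl chloride is a hard and very fast electrophile. The fallback separates the two acylations and uses known reaction types. It sets out from diester 3 and diene 8 and returns at 11.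
- Mono-saponification of 3 (KOH, 1 equiv, EtOH, rt) should give the half ester 2-(ethoxycarbonyl)-3,3-dimethylpent-4-enoic acid F1.
- Oxalyl chloride with catalytic DMF converts it into ethyl 2-(chlorocarbonyl)-3,3-dimethylpent-4-enoate F2.
- F2 acylates the terminal carbon of 8 (Me3SiOTf cat., CH2Cl2, −78 °C to 20 °C, aqueous work-up), the established C-acylation of 1,3-bis-silyl enol ethers by acid chlorides, to give ethyl 2-(2-methylbut-3-en-2-yl)-3,5,7-trioxooctanoate F3.
- F3 is closed in a separate operation with Mg(OMe)2 in MeOH at reflux, the biomimetic Claisen (Dieckmann-type) cyclisation of 3,5,7-triketo esters to acylphloroglucinols. The ester is a slower electrophile, lactone formation is reversible under methoxide, and the magnesium chelate directs the attack to carbon.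

Second, step 8. The phenoxide may close on the α-carbon (five-membered closure leading to an aurone), a pathway favoured when an alkoxy group sits on the other side of the carbonyl, and the flavonol may be over-oxidised by excess alkaline peroxide. The fallback separates ring closure from C3 oxygenation. It sets out from chalcone 14 and returns at 16.
- Oxidative cyclisation with catalytic I2 in DMSO at 120 °C should give the flavone 5,7-bis(methoxymethoxy)-2-(4-methoxyphenyl)-8-(2-methylbut-3-en-2-yl)-4H-chromen-4-one F4.
- Deprotonation at C3 with LiN(iPr)2 in THF at −78 °C (known for 5-alkoxyflavones) and trapping with B(OMe)3 gives dimethyl [5,7-bis(methoxymethoxy)-2-(4-methoxyphenyl)-8-(2-methylbut-3-en-2-yl)-4-oxo-4H-chromen-3-yl]boronate F5.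
- F5 is oxidised in the same flask with H2O2 and AcOH to 16.

Third, step 9. The acid needed to cleave the hindered C7 acetal may protonate the vinyl group, and the neighbouring C7 hydroxyl may then trap the cation to close a dihydrofuran ring. The fallback changes the protecting group so that the last step is neutral. It sets out from 11 and returns at 17.
- Allyl bromide and K2CO3 in acetone at reflux should give 1-[2-hydroxy-3-(2-methylbut-3-en-2-yl)-4,6-bis(prop-2-en-1-yloxy)phenyl]ethan-1-one F6, with the same site preference as in step 6.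
- Claisen–Schmidt condensation with 13 gives (2E)-1-[2-hydroxy-3-(2-methylbut-3-en-2-yl)-4,6-bis(prop-2-en-1-yloxy)phenyl]-3-(4-methoxyphenyl)prop-2-en-1-one F7.
- Algar–Flynn–Oyamada oxidation passes through (2R*,3R*)-3-hydroxy-2-(4-methoxyphenyl)-8-(2-methylbut-3-en-2-yl)-5,7-bis(prop-2-en-1-yloxy)-2,3-dihydro-4H-chromen-4-one F8 (not isolated) to 3-hydroxy-2-(4-methoxyphenyl)-8-(2-methylbut-3-en-2-yl)-5,7-bis(prop-2-en-1-yloxy)-4H-chromen-4-one F9.
- Pd(PPh3)4 (zerovalent palladium, 5 mol %) with morpholine in THF at rt removes both O-allyl groups through π-allyl complexes. The carbon-bound 2-methylbut-3-en-2-yl group has no leaving group and should be untouched, so 17 results.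

Further compounds
F1 | step 5 | 2-(ethoxycarbonyl)-3,3-dimethylpent-4-enoic acid | CCOC(=O)C(C(C)(C)C=C)C(=O)O
F2 | step 5 | ethyl 2-(chlorocarbonyl)-3,3-dimethylpent-4-enoate | CCOC(=O)C(C(C)(C)C=C)C(Cl)=O
F3 | step 5 | ethyl 2-(2-methylbut-3-en-2-yl)-3,5,7-trioxooctanoate | CCOC(=O)C(C(C)(C)C=C)C(=O)CC(=O)CC(C)=O
F4 | step 8 | 5,7-bis(methoxymethoxy)-2-(4-methoxyphenyl)-8-(2-methylbut-3-en-2-yl)-4H-chromen-4-one | COCOc1cc(OCOC)c(C(C)(C)C=C)c2oc(-c3ccc(OC)cc3)cc(=O)c12
F5 | step 8 | dimethyl [5,7-bis(methoxymethoxy)-2-(4-methoxyphenyl)-8-(2-methylbut-3-en-2-yl)-4-oxo-4H-chromen-3-yl]boronate | COCOc1cc(OCOC)c(C(C)(C)C=C)c2oc(-c3ccc(OC)cc3)c(B(OC)OC)c(=O)c12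
F6 | step 9 | 1-[2-hydroxy-3-(2-methylbut-3-en-2-yl)-4,6-bis(prop-2-en-1-yloxy)phenyl]ethan-1-one | CC(=O)c1c(OCC=C)cc(OCC=C)c(C(C)(C)C=C)c1O
F7 | step 9 | (2E)-1-[2-hydroxy-3-(2-methylbut-3-en-2-yl)-4,6-bis(prop-2-en-1-yloxy)phenyl]-3-(4-methoxyphenyl)prop-2-en-1-one | COc1ccc(/C=C/C(=O)c2c(OCC=C)cc(OCC=C)c(C(C)(C)C=C)c2O)cc1
F8 | step 9 | (2R*,3R*)-3-hydroxy-2-(4-methoxyphenyl)-8-(2-methylbut-3-en-2-yl)-5,7-bis(prop-2-en-1-yloxy)-2,3-dihydro-4H-chromen-4-one (racemic trans; one enantiomer drawn) | C=CCOc1cc(OCC=C)c(C(C)(C)C=C)c2O[C@H](c3ccc(OC)cc3)[C@@H](O)C(=O)c12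
F9 | step 9 | 3-hydroxy-2-(4-methoxyphenyl)-8-(2-methylbut-3-en-2-yl)-5,7-bis(prop-2-en-1-yloxy)-4H-chromen-4-one | C=CCOc1cc(OCC=C)c(C(C)(C)C=C)c2oc(-c3ccc(OC)cc3)c(O)c(=O)c12
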